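Assumptions: cembrane numbering is used (C1 = lactone β‑CH, C3/C4 = epoxide, C13 = CH‑OAc, C14 = lactone O‑CH, C15/C16/C17 = C(=CH2)–C=O). C13′ is the malate carboxyl carbon that is later lost as CO2. Compounds 1 and 2 are taken as commercial.

## Retrosynthetic overview
1. Target 11 comes from acetylation of 10. The 14‑membered ring of 10 is closed at C13–C14 by a photoredox/Cr decarboxylative addition of lactone acid 9 to its own enal.
2. Enal 9 comes from allylic oxidation of the farnesyl terminus of 8. The α‑methylene lactone of 8 comes from terminal alkyne 7 plus CO2 (C15–C16 bond), followed by lactonisation on O14.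
3. The alkyne and epoxide of 7 are released together from δ‑iodolactol 6. Iodolactonisation of diacid 4 relays stereochemistry from C1 to C3/C4.
4. Diacid 4 comes from Fráter–Seebach alkylation of dimethyl L‑malate, the only chiral input, with farnesyl bromide, which supplies C2–C13 and all E‑alkenes.
5. Ring order: temporary δ‑iodolactone, then epoxide, then γ‑lactone, then 14‑membered carbocycle.

## Route

**Step 1**
Reactants: 1 dimethyl (S)‑malate; 2 (2E,6E)‑farnesyl bromide
Product: 3 dimethyl (2S,3R)‑2‑hydroxy‑3‑[(2E,6E)‑farnesyl]butanedioate
Conditions: LiHMDS (2.2 equiv), THF, −78 → −20 °C; then 2, −78 → −10 °C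
Reagents that add atoms: none
Why: Fráter–Seebach alkylation, in which the Li‑chelated alkoxide/enolate dianion takes the allylic bromide (SN2, alkene geometry untouched) anti to the C14 CO2Me group, so the purchased C14 centre sets C1 (anti, typically ≥9:1, minor isomer removed by chromatography).

**Step 2**
Reactants: 3
Product: 4 (2S,3R)‑2‑hydroxy‑3‑farnesylbutanedioic acid
Conditions: LiOH (4 equiv), THF/H2O, 0 °C → rt; KHSO4 to pH 3
Reagents that add atoms: water/hydroxide, O ([Li+].[OH-])
Why: Plain saponification that touches no stereocentre and frees both the C15 carboxylate for the relay and the C13′ carboxyl used later as the radical precursor.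

**Step 3**
Reactants: 4
Product: 5 (2S)‑2‑hydroxy‑2‑{(3R,5R,6S)‑5‑iodo‑6‑methyl‑6‑[(3E)‑4,8‑dimethylnona‑3,7‑dienyl]‑2‑oxooxan‑3‑yl}acetic acid
Conditions: I2 (2.5 equiv), NaHCO3, MeCN, 0 °C, dark
Reagents that add atoms: iodine, II
Why: Bartlett‑type iodolactonisation, in which the C15 carboxylate opens the iodonium of the nearby C3=C4 alkene in Markovnikov 6‑endo fashion through a chair with the C1 side chain, the iodine and the C5 chain all equatorial, so anti addition to the E‑alkene fixes C3 (C–I) and C4 (C–O) relative to C1 (expected about 5:1), while the remote alkenes have no internal nucleophile and only form iodonium ions reversibly.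

**Step 4**
Reactants: 5
Product: 6, the corresponding δ‑lactol (2‑hydroxyoxane, anomeric mixture)
Conditions: Sia2BH (5 equiv), THF, 0 °C → rt; MeOH, then pH 7 H2O2
Reagents that add atoms: none
Why: Disiamylborane reduction of a lactone to the lactol, in which CO2H and OH only evolve H2 and the hindered borane leaves the trisubstituted alkenes and the secondary iodide alone, so no stereocentre changes.

**Step 5**
Reactants: 6
Product: 7 (2S,3S)‑2‑hydroxy‑3‑({(2S,3S)‑3‑methyl‑3‑[(3E)‑4,8‑dimethylnona‑3,7‑dienyl]oxiran‑2‑yl}methyl)pent‑4‑ynoic acid, kept as its K salt and never acidified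
Conditions: Bestmann–Ohira reagent (1.5 equiv), K2CO3 (5 equiv), MeOH, 0 °C → rt
Reagents that add atoms: dimethyl (1‑diazo‑2‑oxopropyl)phosphonate, COP(=O)(OC)C(=[N+]=[N-])C(C)=O (supplies C17)
Why: Ohira–Bestmann homologation run as a cascade, in which the lactol opens in basic methanol, the C4 alkoxide displaces the anti‑periplanar C3 iodide (SN2 inversion) to give the (3S,4S)‑trans‑epoxide, and the aldehyde released becomes the terminal alkyne without touching C1.

**Step 6**
Reactants: 7
Product: 8 (2S,3S)‑4‑methylidene‑5‑oxo‑3‑({(2S,3S)‑epoxide side chain as in 7}methyl)oxolane‑2‑carboxylic acid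
Conditions: Ni(bpy)3(BF4)2 (10 mol %), CO2 (1 atm), n‑Bu4NBF4, DMF, Mg(+)/C felt(−), constant current, rt; then 2‑chloro‑1‑methylpyridinium iodide (1.0 equiv), Et3N (one pot)
Reagents that add atoms: carbon dioxide, O=C=O (supplies C16)
Why: Nickel‑catalysed electroreductive hydrocarboxylation of a terminal alkyne places CO2 on the internal carbon via an oxanickelacycle to give the 2‑substituted acrylate, and Mukaiyama lactonisation of this more basic carboxylate, the only one with an intramolecular OH partner, closes the trans α‑methylene‑γ‑lactone under non‑acidic conditions with the C14–O bond retained.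

**Step 7**
Reactants: 8
Product: 9, the (2E)‑terminal enal of 8 (C13H3 → C13HO)
Conditions: SeO2 (0.3 equiv), t‑BuOOH, CH2Cl2, 0 °C → rt; crude alcohol/aldehyde mixture then treated with DMP, NaHCO3 (telescoped)
Reagents that add atoms: selenium dioxide, O=[Se]=O; tert‑butyl hydroperoxide, CC(C)(C)OO (oxygen source)
Why: Sharpless–Umbreit allylic oxidation (ene/[2,3]) selects the (E)‑methyl of the terminal, most electron‑rich gem‑dimethyl alkene (about 50 % is typical for farnesyl systems), the acrylate alkene is inert, and DMP converges the mixture on the enal.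

**Step 8**
Reactants: 9
Product: 10 13‑deacetyl target (1S,3S,4S,13S,14S)
Conditions: 4CzIPN (5 mol %), CrCl2 (20 mol %), dtbbpy (22 mol %), 2,6‑lutidine (2 equiv), DMF, 9 added by syringe pump to 1 mM, 450 nm LEDs, 25 °C, Ar
Reagents that add atoms: none (CO2 is lost)
Why: Proposed new method: a redox‑neutral decarboxylative photoredox/chromium NHK‑type macrocyclisation, in which excited 4CzIPN oxidises the carboxylate, loss of CO2 gives the ring‑confined C14 α‑acyloxy radical, and Cr(II) traps it reversibly (about 10^8 M⁻¹ s⁻¹, faster than Giese pathways at 1 mM) on the face anti to the C1 side chain; the resulting trans alkyl–Cr(III) adds 1,2 to the Cr‑bound enal with retention through a closed four‑centre transition state that places C12 gauche to H14 rather than to the lactone oxygen (predicted 13S,14S syn), lutidinium releases the alkoxide and the reduced photocatalyst regenerates Cr(II); the closest known reaction types are photoredox/Cr additions of allyl and α‑amino radicals to aldehydes and Cr‑mediated or electrochemical NHK couplings of redox‑active esters, none shown for free α‑acyloxy acids or for macrocyclisation.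

**Step 9**
Reactants: 10
Product: 11 target
Conditions: Ac2O, pyridine, DMAP (cat.), CH2Cl2, 0 °C → rt
Reagents that add atoms: acetic anhydride, CC(=O)OC(C)=O
Why: Standard DMAP‑catalysed acylation of the secondary allylic alcohol with retention at C13, under conditions that the epoxide and the α‑methylene lactone tolerate.

## Compound list
1 | dimethyl (S)‑malate | COC(=O)C[C@H](O)C(=O)OC | starting material
2 | (2E,6E)‑farnesyl bromide | BrC/C=C(\C)CC/C=C(\C)CCC=C(C)C | starting material
3 | dimethyl (2S,3R)‑2‑hydroxy‑3‑farnesylbutanedioate | COC(=O)[C@@H]([C@H](O)C(=O)OC)C/C=C(\C)CC/C=C(\C)CCC=C(C)C | intermediate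
4 | (2S,3R)‑2‑hydroxy‑3‑farnesylbutanedioic acid | OC(=O)[C@@H]([C@H](O)C(=O)O)C/C=C(\C)CC/C=C(\C)CCC=C(C)C | intermediate
5 | δ‑iodolactone acid | O=C1O[C@@](C)(CC/C=C(\C)CCC=C(C)C)[C@H](I)C[C@@H]1[C@H](O)C(=O)O | intermediate
6 | δ‑iodolactol acid (anomers) | OC1O[C@@](C)(CC/C=C(\C)CCC=C(C)C)[C@H](I)C[C@@H]1[C@H](O)C(=O)O | intermediate
7 | epoxy‑alkynyl α‑hydroxy acid | C#C[C@@H]([C@H](O)C(=O)O)C[C@@H]1O[C@@]1(C)CC/C=C(\C)CCC=C(C)C | intermediate
8 | α‑methylene lactone acid | C=C1C(=O)O[C@H](C(=O)O)[C@H]1C[C@@H]1O[C@@]1(C)CC/C=C(\C)CCC=C(C)C | intermediate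
9 | enal lactone acid | C=C1C(=O)O[C@H](C(=O)O)[C@H]1C[C@@H]1O[C@@]1(C)CC/C=C(\C)CC/C=C(\C)C=O | intermediate
10 | 13‑deacetyl target | C=C1C(=O)O[C@H]2[C@H]1C[C@@H]1O[C@@]1(C)CC/C=C(\C)CC/C=C(\C)[C@@H]2O | intermediate
11 | target | C=C1C(=O)O[C@H]2[C@H]1C[C@@H]1O[C@@]1(C)CC/C=C(\C)CC/C=C(\C)[C@@H]2OC(C)=O | target

## Summary
Total steps: 9 (steps 6 and 7 are two‑stage one‑pot or telescoped operations). Longest linear sequence: 9.

**Steps most likely to fail**
1. **Step 8 (new macrocyclisation).** The risks are slow addition of the α‑acyloxyalkyl‑Cr species, Giese side reactions and the wrong C13 configuration. The fallback uses known chemistry and closes the ring at C12–C13 instead.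
   - Keep the malate C13′ carbon as an aldehyde.
   - Alkylate 1 with the 13‑nor‑12‑iodo analogue of 2, made from geranyl acetate by SeO2 oxidation, bromination, 2‑butynyllithium, then Cp2ZrHCl/I2.
   - Run a classical stoichiometric CrCl2/NiCl2 NHK macrocyclisation, and convert the Felkin alcohol directly to the 13S acetate by Mitsunobu reaction with AcOH.
   - If only C13 is wrong in step 8, use DMP oxidation followed by Luche reduction, which under Felkin control gives 13S.
2. **Step 3 (face and regioselectivity of the relay, and competition from the C14–OH).** The fallback drops halocyclisation and epoxidises diester 3 with VO(acac)2/t‑BuOOH. The free C14–OH then acts as a bishomoallylic director and selects the proximal alkene. The C15 ester is afterwards reduced to the aldehyde for the Ohira–Bestmann step.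
3. **Step 6 (electrocarboxylation regiochemistry and epoxide survival on a polyfunctional salt).** The fallback builds C15–C16 from CO instead of CO2. Mo‑catalysed Markovnikov hydrostannation and iododestannylation of the methyl ester of 7 give the 2‑iodo‑1‑alkene. Pd(0)/CO/Et3N carbonylative lactonisation and Me3SnOH ester cleavage follow.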